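**Retrosynthetic overview** (labdane numbering C1–C20 is used for every intermediate)
1. Late bonds: the C19–O ester (acylation of diol 27), the side-chain diene (ethylene enyne metathesis of a C13 alkyne), and the C8 carbinol (α-epoxidation and hydride opening of an 8(17)-alkene made from a C8 ketone).
2. The C9 side chain comes from α-methylenation and conjugate propargylation of a C8 silyl enol ether; the C4 quaternary centre and C5–H come from reductive enol triflation, methoxycarbonylation and reductive methylation of a C4 enone.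
3. Rings A and B are formed together, in one step, by an intramolecular Diels–Alder reaction of the achiral, acyclic ynone–silyloxydiene 11 (new bonds C5–C10 and C6–C7); no ring exists before it.
4. Enabling feature: in ring B, C8 carries oxygen and C5, para to C8 across C6–C7, carries the ring A carbon C4, which can be a ketone. This 1,4-relation of C8–O and C4=O, with the quaternary C10 at the other diene terminus, is the retron of a 2-silyloxydiene (C7=C8–C9=C10) plus an ynone (C4(=O)–C5≡C6); the methylenes C1–C3 of ring A are the tether.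
5. Compound 11 is made in six steps from hex-5-yn-1-ol by carboalumination/acylation.

Key step: step 7

Remark: the enantiomer of the oxazaborolidinium catalyst in step 7 is the one that gives the configuration drawn; the catalyst comes from diphenylprolinol, and one calibration run settles the choice of hand.

**Step 1**
Reactants: 1 hex-5-yn-1-ol; 2 acetyl chloride (two equivalents enter the product)
Product: 4 (E)-5-methyl-7-oxooct-5-en-1-yl acetate, via alkenylalane 3 (not isolated)
Conditions: Me3Al (3 equiv), Cp2ZrCl2 (0.25 equiv), CH2Cl2, 0 °C → rt; volatiles removed; then AcCl (3 equiv), Pd(PPh3)4 (5 mol %), THF, 0 °C → rt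
Reagents that add atoms: trimethylaluminium, C[Al](C)C
Why: Negishi zirconium-catalysed carboalumination adds methyl and aluminium syn across the terminal alkyne of the aluminium alkoxide of 1 (methyl to the internal carbon), and palladium-catalysed acylation of the alkenylalane with retention, together with O-acetylation of the alkoxide, should give the (E)-enone with the chain trans to the acyl group.

**Step 2**
Reactants: 4 (E)-5-methyl-7-oxooct-5-en-1-yl acetate
Product: 6 (E)-5-methyl-7-[(triisopropylsilyl)oxy]octa-5,7-dien-1-yl acetate, via lithium dienolate 5 (not isolated)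
Conditions: LiN(SiMe3)2 (1.1 equiv), THF, −78 °C; then TIPSOTf, −78 → 0 °C
Reagents that add atoms: triisopropylsilyl trifluoromethanesulfonate, CC(C)[Si](OS(=O)(=O)C(F)(F)F)(C(C)C)C(C)C
Why: Kinetic deprotonation of the enone at the α′-methyl group gives the cross-conjugated lithium dienolate, whose O-silylation gives the 2-silyloxy-1,3-diene, while the much less acidic acetate is left alone at −78 °C.

**Step 3**
Reactants: 6 (E)-5-methyl-7-[(triisopropylsilyl)oxy]octa-5,7-dien-1-yl acetate
Product: 7 (E)-5-methyl-7-[(triisopropylsilyl)oxy]octa-5,7-dien-1-ol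
Conditions: K2CO3 (0.2 equiv), MeOH, 0 °C
Reagents that add atoms: none
Why: Base-catalysed transesterification removes the primary acetate, and the hindered triisopropylsilyl dienol ether should survive cold methanolic carbonate.

**Step 4**
Reactants: 7 (E)-5-methyl-7-[(triisopropylsilyl)oxy]octa-5,7-dien-1-ol
Product: 8 (E)-5-methyl-7-[(triisopropylsilyl)oxy]octa-5,7-dienal
Conditions: (n-Pr4N)RuO4 (5 mol %), NMO, 4 Å MS, CH2Cl2, 0 °C → rt
Reagents that add atoms: none
Why: Ley–Griffith oxidation is neutral and stops at the aldehyde, so the acid-sensitive silyl dienol ether is kept.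

**Step 5**
Reactants: 8 (E)-5-methyl-7-[(triisopropylsilyl)oxy]octa-5,7-dienal; 9 ethynylmagnesium bromide
Product: 10 (E)-7-methyl-9-[(triisopropylsilyl)oxy]deca-7,9-dien-1-yn-3-ol
Conditions: HC≡CMgBr (0.5 M in THF), THF, −78 → 0 °C; aq. NH4Cl
Reagents that add atoms: none
Why: Grignard 1,2-addition to the unhindered aldehyde gives the propargylic alcohol, whose racemic carbinol centre is erased in step 6.

**Step 6**
Reactants: 10 (E)-7-methyl-9-[(triisopropylsilyl)oxy]deca-7,9-dien-1-yn-3-ol
Product: 11 (E)-7-methyl-9-[(triisopropylsilyl)oxy]deca-7,9-dien-1-yn-3-one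
Conditions: MnO2 (activated, excess), CH2Cl2, rt; filtered cold and used at once
Reagents that add atoms: none
Why: Activated MnO2 oxidises propargylic alcohols under neutral conditions to the terminal ynone, which is taken on immediately to avoid uncatalysed cyclization.

**Step 7**
Reactants: 11 (E)-7-methyl-9-[(triisopropylsilyl)oxy]deca-7,9-dien-1-yn-3-one
Product: 12 (R)-4a-methyl-6-[(triisopropylsilyl)oxy]-3,4,4a,7-tetrahydronaphthalen-1(2H)-one
Conditions: oxazaborolidinium triflimide of the appropriate handedness for (R)-12, made from 3,3-diphenyl-1-(o-tolyl)tetrahydro-1H,3H-pyrrolo[1,2-c][1,3,2]oxazaborole and Tf2NH (20 mol %), CH2Cl2 (0.01 M), −78 → −40 °C; Et3N quench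
Reagents that add atoms: none
Why: Proposed new method: the boron Lewis acid binds the ynone carbonyl and lowers its LUMO, so the electron-rich 2-silyloxydiene should add across C5≡C6 in a concerted but asynchronous [4+2] cycloaddition in which the polarity-matched C6–C7 bond (silyl enol ether terminus C7 to the ynone β-carbon) leads and the hindered C5–C10 bond follows. The closest known reaction types are the cationic oxazaborolidine-catalysed enantioselective Diels–Alder reactions of α,β-acetylenic ketones and of enones with 2-silyloxydienes, and thermal type 1 intramolecular Diels–Alder reactions of dienyl ynones. Ring B closes as the [4+2] ring (C7=C8–C9=C10 plus C5≡C6), and ring A closes through the same C5–C10 bond in the fused mode (6-exo at the diene terminus), because the tether C1–C2–C3–C4 joins C10 to C5 and the bridged mode would need a ten-membered ring. The only new stereocentre is the quaternary C10: the alkyne dienophile leaves C5 trigonal and removes any endo/exo question, and the aryl groups of the catalyst shield one face of the bound ynone so that C5 should bond to a single face of the C9=C10 terminus. The step needs fused regioselectivity (secured by tether length and the 1,4-relation of C8–O and C4=O), the E-geometry at C9=C10 that puts the tether outside and the methyl group inside the s-cis diene (set in step 1), and dominance of the catalysed intramolecular path over racemic background and intermolecular Mukaiyama–Michael addition (low temperature, high dilution, and a slim alkyne dienophile that tolerates the inside methyl group).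

**Step 8**
Reactants: 12 (R)-4a-methyl-6-[(triisopropylsilyl)oxy]-3,4,4a,7-tetrahydronaphthalen-1(2H)-one
Product: 14 (R)-4a-methyl-6-[(triisopropylsilyl)oxy]-2,3,4,4a,7,8-hexahydronaphthalen-1-yl trifluoromethanesulfonate, via lithium enolate 13 (not isolated)
Conditions: Li (2.2 equiv), NH3(l)/THF, t-BuOH (1 equiv), −78 °C; NH3 evaporated; then PhNTf2, THF, 0 °C
Reagents that add atoms: N-phenylbis(trifluoromethanesulfonimide), O=S(=O)(N(c1ccccc1)S(=O)(=O)C(F)(F)F)C(F)(F)F
Why: Dissolving-metal reduction of the enone protonates C6 and gives the tetrasubstituted C4=C5 lithium enolate regiospecifically, which is trapped on oxygen (reductive enol triflation), the silyl enol ether being inert.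

**Step 9**
Reactants: 14 (R)-4a-methyl-6-[(triisopropylsilyl)oxy]-2,3,4,4a,7,8-hexahydronaphthalen-1-yl trifluoromethanesulfonate
Product: 15 methyl (R)-4a-methyl-6-[(triisopropylsilyl)oxy]-2,3,4,4a,7,8-hexahydronaphthalene-1-carboxylate
Conditions: Pd(OAc)2 (10 mol %), dppp, CO (1 atm), MeOH, Et3N, DMF, 60 °C
Reagents that add atoms: carbon monoxide, [C-]#[O+]; methanol, CO
Why: Palladium-catalysed methoxycarbonylation of the enol triflate (oxidative addition, CO insertion, methanolysis) installs C19 as the conjugated methyl ester.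

**Step 10**
Reactants: 15 methyl (R)-4a-methyl-6-[(triisopropylsilyl)oxy]-2,3,4,4a,7,8-hexahydronaphthalene-1-carboxylate
Product: 17 methyl 8-[(triisopropylsilyl)oxy]-11,12,13,14,15,16,17-heptanorlabd-8-en-19-oate, via lithium ester enolate 16 (not isolated)
Conditions: Li (2.2 equiv), NH3(l)/THF, t-BuOH (1 equiv), −78 °C; then MeI, −78 → −33 °C
Reagents that add atoms: iodomethane, CI
Why: In this dissolving-metal reductive alkylation the β-carbon C5 should be protonated axially to ring A (Stork rule, giving the trans-decalin with 5α-H anti to the C10 methyl group), and the resulting ester enolate should be methylated from the equatorial α-face, the β-face being blocked by the 1,3-diaxial C10 methyl group, so that C4 carries the α-methyl and the axial β-CO2Me group.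

**Step 11**
Reactants: 17 methyl 8-[(triisopropylsilyl)oxy]-11,12,13,14,15,16,17-heptanorlabd-8-en-19-oate
Product: 20 methyl 8-oxo-12,13,14,15,16,17-hexanorlabd-9(11)-en-19-oate, via Mannich base 18 (not isolated), via methiodide 19 (not isolated)
Conditions: Me2N=CH2 I (Eschenmoser's salt), CH2Cl2, rt; then MeI, rt; then DBU, rt
Reagents that add atoms: N,N-dimethylmethyleneiminium iodide, C=[N+](C)C.[I-]
Why: The regiodefined silyl enol ether delivered by the cycloaddition reacts at C9 with the small iminium electrophile (Mannich reaction), and quaternisation followed by E1cB elimination gives the α-methylene ketone.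

**Step 12**
Reactants: 20 methyl 8-oxo-12,13,14,15,16,17-hexanorlabd-9(11)-en-19-oate; 21 allenyltributylstannane
Product: 23 methyl 8-oxo-15,16,17-trinorlabd-13-yn-19-oate, via titanium enolate 22 (not isolated)
Conditions: CH2=C=CHSnBu3, TiCl4, CH2Cl2, −78 °C; aq. NaHCO3; then K2CO3, MeOH, rt
Reagents that add atoms: none
Why: TiCl4-promoted conjugate propargylation (SE2′ attack of the allenylstannane γ-carbon on C11) builds the but-3-ynyl chain, and base equilibration sets C9 under thermodynamic control with the side chain equatorial (9β, 9α-H).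

**Step 13**
Reactants: 23 methyl 8-oxo-15,16,17-trinorlabd-13-yn-19-oate
Product: 24 methyl 15,16-dinorlabd-8(17)-en-13-yn-19-oate
Conditions: Ph3PCH3Br, KN(SiMe3)2, THF, 0 °C; then 23, rt → 50 °C
Reagents that add atoms: methyltriphenylphosphonium bromide, C[P+](c1ccccc1)(c1ccccc1)c1ccccc1.[Br-]
Why: Wittig methylenation converts the C8 ketone into the exocyclic 8(17)-alkene, and the non-stabilised ylide should not attack the hindered axial ester or the terminal alkyne.

**Step 14**
Reactants: 24 methyl 15,16-dinorlabd-8(17)-en-13-yn-19-oate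
Product: 25 methyl 8α,17-epoxy-15,16-dinorlabd-13-yn-19-oate
Conditions: mCPBA, NaHCO3, CH2Cl2, 0 °C
Reagents that add atoms: 3-chloroperoxybenzoic acid, OOC(=O)c1cccc(Cl)c1
Why: Peracid epoxidation of the 1,1-disubstituted alkene should occur from the equatorial α-face, because the axial C10 methyl group shields the β-face, and the terminal alkyne is far less reactive.

**Step 15**
Reactants: 25 methyl 8α,17-epoxy-15,16-dinorlabd-13-yn-19-oate
Product: 26 15,16-dinorlabd-13-yne-8α,19-diol
Conditions: LiAlH4, THF, 0 °C → reflux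
Reagents that add atoms: none
Why: Hydride opens the epoxide at the primary C17 to give the tertiary 8α-alcohol with the 8β-methyl group (C8 configuration retained from step 14) and reduces the neopentyl ester to the C19 primary alcohol in the same operation.

**Step 16**
Reactants: 26 15,16-dinorlabd-13-yne-8α,19-diol
Product: 27 labda-13(16),14-diene-8α,19-diol
Conditions: ethylene (1 atm), second-generation Grubbs catalyst (H2IMes)(PCy3)Cl2Ru=CHPh (5 mol %), toluene, 60 °C
Reagents that add atoms: ethylene, C=C
Why: Ethylene–alkyne cross enyne metathesis converts the terminal alkyne into the 2-substituted buta-1,3-diene; free hydroxyl groups are tolerated and no other alkene is present.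

**Step 17**
Reactants: 27 labda-13(16),14-diene-8α,19-diol; 28 (E)-4-methoxycinnamoyl chloride
Product: 29 8α-hydroxylabda-13(16),14-dien-19-yl (E)-3-(4-methoxyphenyl)prop-2-enoate
Conditions: pyridine, DMAP (cat.), CH2Cl2, 0 °C → rt
Reagents that add atoms: none
Why: DMAP-catalysed acylation should be selective for the primary C19 hydroxyl because the tertiary 8-hydroxyl is unreactive, and the E-alkene comes from the reagent.

**Compound list**
1 | hex-5-yn-1-ol | OCCCCC#C | starting material
2 | acetyl chloride | CC(Cl)=O | starting material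
3 | dimethyl[(E)-6-(dimethylaluminiooxy)-2-methylhex-1-enyl]alane (alkenylalane) | C[Al](C)OCCCC/C(C)=C/[Al](C)C | intermediate
4 | (E)-5-methyl-7-oxooct-5-en-1-yl acetate | CC(=O)OCCCC/C(C)=C/C(C)=O | intermediate
5 | lithium dienolate of 4 (cross-conjugated, oxygen on C7 of the octene chain) | CC(=O)OCCCC/C(C)=C/C(=C)[O-].[Li+] | intermediate
6 | (E)-5-methyl-7-[(triisopropylsilyl)oxy]octa-5,7-dien-1-yl acetate | CC(=O)OCCCC/C(C)=C/C(=C)O[Si](C(C)C)(C(C)C)C(C)C | intermediate
7 | (E)-5-methyl-7-[(triisopropylsilyl)oxy]octa-5,7-dien-1-ol | OCCCC/C(C)=C/C(=C)O[Si](C(C)C)(C(C)C)C(C)C | intermediate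
8 | (E)-5-methyl-7-[(triisopropylsilyl)oxy]octa-5,7-dienal | O=CCCC/C(C)=C/C(=C)O[Si](C(C)C)(C(C)C)C(C)C | intermediate
9 | ethynylmagnesium bromide | C#C[Mg]Br | starting material
10 | (E)-7-methyl-9-[(triisopropylsilyl)oxy]deca-7,9-dien-1-yn-3-ol (racemic carbinol) | C#CC(O)CCC/C(C)=C/C(=C)O[Si](C(C)C)(C(C)C)C(C)C | intermediate
11 | (E)-7-methyl-9-[(triisopropylsilyl)oxy]deca-7,9-dien-1-yn-3-one | C#CC(=O)CCC/C(C)=C/C(=C)O[Si](C(C)C)(C(C)C)C(C)C | intermediate
12 | (R)-4a-methyl-6-[(triisopropylsilyl)oxy]-3,4,4a,7-tetrahydronaphthalen-1(2H)-one (C4 ketone, C5=C6, C8 silyl enol ether, 10β-methyl) | C[C@]12CCCC(=O)C1=CCC(O[Si](C(C)C)(C(C)C)C(C)C)=C2 | intermediate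
13 | lithium C4=C5 enolate of the 5,6-dihydro ketone | C[C@]12CCCC([O-])=C1CCC(O[Si](C(C)C)(C(C)C)C(C)C)=C2.[Li+] | intermediate
14 | (R)-4a-methyl-6-[(triisopropylsilyl)oxy]-2,3,4,4a,7,8-hexahydronaphthalen-1-yl trifluoromethanesulfonate | C[C@]12CCCC(OS(=O)(=O)C(F)(F)F)=C1CCC(O[Si](C(C)C)(C(C)C)C(C)C)=C2 | intermediate
15 | methyl (R)-4a-methyl-6-[(triisopropylsilyl)oxy]-2,3,4,4a,7,8-hexahydronaphthalene-1-carboxylate | C[C@]12CCCC(C(=O)OC)=C1CCC(O[Si](C(C)C)(C(C)C)C(C)C)=C2 | intermediate
16 | lithium ester enolate (C4=C19, 5α-H, 10β-methyl) | C[C@]12CCCC(=C([O-])OC)[C@@H]1CCC(O[Si](C(C)C)(C(C)C)C(C)C)=C2.[Li+] | intermediate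
17 | methyl 8-[(triisopropylsilyl)oxy]-11,12,13,14,15,16,17-heptanorlabd-8-en-19-oate (4α-methyl, 4β-CO2Me, 5α-H, 10β-methyl) | C[C@]12CCC[C@](C)(C(=O)OC)[C@@H]1CCC(O[Si](C(C)C)(C(C)C)C(C)C)=C2 | intermediate
18 | Mannich base, 9-(dimethylaminomethyl) 8-ketone (C9 epimers) | C[C@]12CCC[C@](C)(C(=O)OC)[C@@H]1CCC(=O)C2CN(C)C | intermediate
19 | methiodide of 18 | C[C@]12CCC[C@](C)(C(=O)OC)[C@@H]1CCC(=O)C2C[N+](C)(C)C.[I-] | intermediate
20 | methyl 8-oxo-12,13,14,15,16,17-hexanorlabd-9(11)-en-19-oate | C[C@]12CCC[C@](C)(C(=O)OC)[C@@H]1CCC(=O)C2=C | intermediate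
21 | allenyltributylstannane | C=C=C[Sn](CCCC)(CCCC)CCCC | starting material
22 | trichlorotitanium C8=C9 enolate carrying the but-3-ynyl chain on C9 | C[C@]12CCC[C@](C)(C(=O)OC)[C@@H]1CCC(O[Ti](Cl)(Cl)Cl)=C2CCC#C | intermediate
23 | methyl 8-oxo-15,16,17-trinorlabd-13-yn-19-oate (9β side chain, 9α-H) | C#CCC[C@@H]1[C@@]2(C)CCC[C@](C)(C(=O)OC)[C@@H]2CCC1=O | intermediate
24 | methyl 15,16-dinorlabd-8(17)-en-13-yn-19-oate | C#CCC[C@@H]1[C@@]2(C)CCC[C@](C)(C(=O)OC)[C@@H]2CCC1=C | intermediate
25 | methyl 8α,17-epoxy-15,16-dinorlabd-13-yn-19-oate | C#CCC[C@@H]1[C@@]2(C)CCC[C@](C)(C(=O)OC)[C@@H]2CC[C@@]1(C3)O3 | intermediate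
26 | 15,16-dinorlabd-13-yne-8α,19-diol | C#CCC[C@@H]1[C@@]2(C)CCC[C@](C)(CO)[C@@H]2CC[C@@]1(C)O | intermediate
27 | labda-13(16),14-diene-8α,19-diol | C=CC(=C)CC[C@@H]1[C@@]2(C)CCC[C@](C)(CO)[C@@H]2CC[C@@]1(C)O | intermediate
28 | (E)-4-methoxycinnamoyl chloride | COc1ccc(/C=C/C(Cl)=O)cc1 | starting material
29 | 8α-hydroxylabda-13(16),14-dien-19-yl (E)-3-(4-methoxyphenyl)prop-2-enoate (CNP0249194.1) | C=CC(=C)CC[C@@H]1[C@@]2(C)CCC[C@](C)(COC(=O)/C=C/c3ccc(OC)cc3)[C@@H]2CC[C@@]1(C)O | target

**Step count and risks**
Total steps: 17. Longest linear sequence: 17 steps (1 → 29).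

Steps most likely to fail:

1. Step 7 (Proposed new method). The catalyst may discriminate the two faces poorly, the uncatalysed racemic cyclization or intermolecular Mukaiyama–Michael oligomerization may compete, or the acidic catalyst may protodesilylate the silyl enol ether. Fallback, from 11 back to 12, by known chemistry: heating 11 (toluene, 80 °C, BHT, high dilution) would give the racemic dienone F1 by the thermal cycloaddition. Addition of lithiated (S)-N,S-dimethyl-S-phenylsulfoximine (n-BuLi, THF, −78 °C) to its carbonyl would give two diastereomeric β-hydroxysulfoximines, the adduct of the (R)-ketone F2 and the adduct of the (S)-ketone F3, which are separated by chromatography (Johnson resolution). Thermolysis of F2 (toluene, 110 °C) releases the sulfoximine and returns enantiopure 12.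

2. Step 10. The dissolving-metal step may over-reduce the ester or protonate C5 unselectively. Fallback, from 12 back to 17: hydrogenation of 12 (H2, Pd/C, EtOAc) should add to C5=C6 from the α-face, opposite the C10 methyl group, to give the trans-decalone F4. Kinetic deprotonation at C3 and triflation (KN(SiMe3)2, PhNTf2, THF, −78 °C) would give the Δ3-enol triflate F5, and methoxycarbonylation as in step 9 the Δ3-unsaturated ester F6. Conjugate reduction with LiBH(s-Bu)3 and alkylation of the enolate with MeI/HMPA from the α-face then gives 17.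

3. Step 12. Addition may go 1,2, the stannane may transfer an allenyl instead of a propargyl group, or the Lewis acid may oligomerize the α-methylene ketone. Fallback, from 17 back to 23: palladium-catalysed allylation of the silyl enol ether (allyl methyl carbonate, Pd2(dba)3, dppe, THF, reflux) would put an allyl group on C9 regiospecifically, giving the allyl ketone F7 (9β after equilibration). Chemoselective hydroboration of the terminal alkene (9-BBN, THF; NaBO3) gives the primary alcohol F8, oxidation (Dess–Martin periodinane, NaHCO3) the keto aldehyde F9, and Ohira–Bestmann homologation (dimethyl (1-diazo-2-oxopropyl)phosphonate, K2CO3, MeOH) gives 23.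

**Further compounds**
F1 | step 7 | racemic 4a-methyl-6-[(triisopropylsilyl)oxy]-3,4,4a,7-tetrahydronaphthalen-1(2H)-one (racemate, no descriptor) | CC12CCCC(=O)C1=CCC(O[Si](C(C)C)(C(C)C)C(C)C)=C2
F2 | step 7 | β-hydroxysulfoximine from (R)-12 and the (S)-sulfoximine (carbinol centre unassigned) | C[C@]12CCCC(O)(C[S@@](=O)(=NC)c3ccccc3)C1=CCC(O[Si](C(C)C)(C(C)C)C(C)C)=C2
F3 | step 7 | β-hydroxysulfoximine from the (S)-ketone and the (S)-sulfoximine (carbinol centre unassigned) | C[C@@]12CCCC(O)(C[S@@](=O)(=NC)c3ccccc3)C1=CCC(O[Si](C(C)C)(C(C)C)C(C)C)=C2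
F4 | step 10 | trans-decalone, 4-oxo, 5α-H, 10β-methyl, C8 silyl enol ether | C[C@]12CCCC(=O)[C@@H]1CCC(O[Si](C(C)C)(C(C)C)C(C)C)=C2
F5 | step 10 | Δ3-enol triflate of F4 | C[C@]12CCC=C(OS(=O)(=O)C(F)(F)F)[C@@H]1CCC(O[Si](C(C)C)(C(C)C)C(C)C)=C2
F6 | step 10 | methyl Δ3-ene-4-carboxylate (5α-H, 10β-methyl, C8 silyl enol ether) | C[C@]12CCC=C(C(=O)OC)[C@@H]1CCC(O[Si](C(C)C)(C(C)C)C(C)C)=C2
F7 | step 12 | methyl 8-oxo-14,15,16,17-tetranorlabd-12-en-19-oate (9β-allyl ketone) | C=CC[C@@H]1[C@@]2(C)CCC[C@](C)(C(=O)OC)[C@@H]2CCC1=O
F8 | step 12 | methyl 13-hydroxy-8-oxo-14,15,16,17-tetranorlabdan-19-oate | OCCC[C@@H]1[C@@]2(C)CCC[C@](C)(C(=O)OC)[C@@H]2CCC1=O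
F9 | step 12 | methyl 8,13-dioxo-14,15,16,17-tetranorlabdan-19-oate (keto aldehyde) | O=CCC[C@@H]1[C@@]2(C)CCC[C@](C)(C(=O)OC)[C@@H]2CCC1=O
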